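**Assumptions (one line each)**
- The SMILES is read as the trans-2,5-disubstituted oxolane with (2R) at the carbon bearing the butanoate chain and (5S) at the carbon bearing the alkyne.
- The (R,R)-DACH-phenyl Trost ligand is assumed to ionise the enantiotopic benzoate that leads to the (2R) centre; if the sense is opposite, the (S,S)-ligand is used and nothing else changes.

**Retrosynthetic overview**
1. C10–C11: mono-Sonogashira coupling of a THF-alkyne with the symmetric (E,E)-1,10-dibromodeca-1,9-diene (from deca-1,9-diyne).
2. C8–C9: trans-selective alkynylation of the oxocarbenium ion from a 5-substituted lactol benzoate.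
3. C4–C5 and absolute configuration: Pd-catalysed enantioselective desymmetrisation of meso cis-2,5-dibenzoyloxy-2,5-dihydrofuran with a vinylogous silyl dienolate; one hydrogenation then saturates ring and side chain.
4. The only ring (the oxolane) is never cyclised: it is the furan ring, dearomatised by Pb(IV) 1,4-diacyloxylation in step 1 and saturated in step 4.

**Step 1**
Reactants: 1 furan
Product: 2 cis-2,5-dihydrofuran-2,5-diyl dibenzoate (meso, 2R,5S)
Conditions: Pb(OBz)4 (preformed from Pb(OAc)4 + BzOH), PhH, 60 °C; recrystallise the cis isomer
Reagents that add atoms: lead(IV) benzoate, O=C(O[Pb](OC(=O)c1ccccc1)(OC(=O)c1ccccc1)OC(=O)c1ccccc1)c1ccccc1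
Why: Clauson-Kaas-type oxidative 1,4-diacyloxylation of furan by a Pb(IV) carboxylate destroys the aromaticity and gives the 2,5-diester, from which the crystalline meso cis isomer is isolated.

**Step 2**
Reactants: 3 methyl (E)-but-2-enoate (methyl crotonate)
Product: 4 tert-butyl[(1-methoxybuta-1,3-dien-1-yl)oxy]dimethylsilane (silyl dienolate)
Conditions: LDA, THF–DMPU, −78 °C; TBSCl
Reagents that add atoms: TBSCl, CC(C)(C)[Si](C)(C)Cl
Why: Kinetic γ-deprotonation of the enoate in the presence of a polar cosolvent gives the extended lithium dienolate, which is O-silylated to the silyl ketene acetal (standard vinylogous Mukaiyama donor synthesis).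

**Step 3 (key step)**
Reactants: 2 meso dibenzoate; 4 silyl dienolate (1.2 equiv)
Product: 5 methyl (2E)-4-[(2R,5S)-5-(benzoyloxy)-2,5-dihydrofuran-2-yl]but-2-enoate
Conditions: [Pd(allyl)Cl]2 (2.5 mol%), (R,R)-DACH-phenyl Trost ligand (7.5 mol%), THF, 0 °C → rt
Reagents that add atoms: none besides reactants 2 and 4
Why: Proposed new method: Pd(0)/Trost-ligand ionisation of one enantiotopic benzoate of meso 2 (the enantio-determining event, known for this substrate with soft C- and N-nucleophiles, with net retention by double inversion and attack at the O-bearing allyl terminus) gives a cationic alkoxy-π-allyl-Pd/benzoate ion pair that the neutral silyl dienolate should capture outer-sphere through its γ-carbon (vinylogous Mukaiyama-type, after which benzoate removes the silyl group as TBSOBz and turns the cycle over), setting the (R) centre and leaving the second benzoate cis; the closest known reaction types are Pd-catalysed asymmetric allylic alkylation of meso 2-ene-1,4-diol diesters with malonate-type nucleophiles and γ-selective metal-allyl substitutions with silyl dienolates and silyl ketene acetals.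

**Step 4**
Reactants: 5
Product: 6 methyl 4-[(2R,5S)-5-(benzoyloxy)oxolan-2-yl]butanoate
Conditions: H2 (1 atm), 5% Rh/Al2O3, EtOAc, rt
Reagents that add atoms: none
Why: Heterogeneous hydrogenation saturates the ring alkene and the enoate in one operation, Rh/Al2O3 in neutral EtOAc being chosen to avoid hydrogenolysis of the allylic/anomeric benzoate; C2 is untouched and the anomeric configuration does not matter because it is ionised next.

**Step 5**
Reactants: 6; 7 trimethyl[(tributylstannyl)ethynyl]silane (1.5–2 equiv)
Product: 8 methyl 4-[(2R,5S)-5-[(trimethylsilyl)ethynyl]oxolan-2-yl]butanoate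
Conditions: TMSOTf (1.2 equiv), CH2Cl2, −78 → −40 °C; aq. KF work-up
Reagents that add atoms: none besides reactant 7
Why: TMSOTf ionises 6 to the 5-substituted oxolan-2-ylium ion, which is attacked by the alkynylstannane at the tin-bearing carbon (β-stannyl-stabilised, Bu3Sn lost, TMS kept) preferentially on the face anti to the C5 side chain, setting the (S) centre trans to the chain under substrate control in a Lewis-acid C-glycosylation-type alkynylation (expected about 4–6:1 trans:cis, cis isomer removed by chromatography).

**Step 6**
Reactants: 9 deca-1,9-diyne
Product: 10 (1E,9E)-1,10-dibromodeca-1,9-diene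
Conditions: Cp2Zr(H)Cl (2.3 equiv), THF, rt; NBS (2.3 equiv), 0 °C
Reagents that add atoms: N-bromosuccinimide, O=C1CCC(=O)N1Br
Why: Double Schwartz hydrozirconation is syn and anti-Markovnikov, and bromodezirconation proceeds with retention, giving both (E)-vinyl bromides.

**Step 7**
Reactants: 8; 10 (4 equiv, excess recovered)
Product: 11 Mutafuran C, methyl 4-[(2R,5S)-5-[(3E,11E)-12-bromododeca-3,11-dien-1-yn-1-yl]oxolan-2-yl]butanoate
Conditions: K2CO3, MeOH, rt (in situ C–Si cleavage); then 10, Pd(PPh3)4 (5 mol%), CuI (10 mol%), piperidine, THF, rt, one pot
Reagents that add atoms: none besides reactant 10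
Why: Methanolysis frees the terminal alkyne (transesterification of the methyl ester in MeOH is degenerate) and Sonogashira coupling with one vinyl bromide of the symmetric dibromide proceeds with retention of E geometry, the excess of 10 suppressing double coupling; neither stereocentre is touched.

**Compound list**
1 | furan | c1ccoc1 | starting material
2 | cis-2,5-dihydrofuran-2,5-diyl dibenzoate (meso) | O=C(O[C@H]1C=C[C@@H](OC(=O)c2ccccc2)O1)c1ccccc1 | intermediate
3 | methyl (E)-but-2-enoate | C/C=C/C(=O)OC | starting material
4 | tert-butyl[(1-methoxybuta-1,3-dien-1-yl)oxy]dimethylsilane | C=CC=C(OC)O[Si](C)(C)C(C)(C)C | intermediate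
5 | methyl (2E)-4-[(2R,5S)-5-(benzoyloxy)-2,5-dihydrofuran-2-yl]but-2-enoate | COC(=O)/C=C/C[C@@H]1C=C[C@H](OC(=O)c2ccccc2)O1 | intermediate
6 | methyl 4-[(2R,5S)-5-(benzoyloxy)oxolan-2-yl]butanoate | COC(=O)CCC[C@@H]1CC[C@H](OC(=O)c2ccccc2)O1 | intermediate
7 | trimethyl[(tributylstannyl)ethynyl]silane | CCCC[Sn](CCCC)(CCCC)C#C[Si](C)(C)C | starting material
8 | methyl 4-[(2R,5S)-5-[(trimethylsilyl)ethynyl]oxolan-2-yl]butanoate | COC(=O)CCC[C@@H]1CC[C@@H](C#C[Si](C)(C)C)O1 | intermediate
9 | deca-1,9-diyne | C#CCCCCCCC#C | starting material
10 | (1E,9E)-1,10-dibromodeca-1,9-diene | Br/C=C/CCCCCC/C=C/Br | intermediate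
11 | Mutafuran C | COC(=O)CCC[C@@H]1CC[C@@H](C#C/C=C/CCCCCC/C=C/Br)O1 | target

**Step count**
- Total steps: 7.
- Longest linear sequence: 5 (steps 1 → 3 → 4 → 5 → 7, from furan).

**Three steps most likely to fail, with fallbacks**
1. Step 3 (the neutral dienolate may be too unreactive, or may attack through its α-carbon). Fallback: use a classical soft pronucleophile, methyl 4-nitrobutanoate with Cs2CO3, in the same Pd desymmetrisation (nitronate allylic alkylation is a known class), hydrogenate the ring alkene, then remove the nitro group by radical denitration (Bu3SnH, AIBN). This costs one extra step and rejoins the route at 6.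
2. Step 5 (trans:cis selectivity with a small sp nucleophile may be modest). Fallback: abandon the oxocarbenium alkynylation. Methanolyse 6 to the lactol, methylenate by Wittig to methyl (5R)-5-hydroxynon-8-enoate, and close the ring by Co(II)-catalysed aerobic (Mukaiyama-type) oxidative cyclisation, which gives trans-2-hydroxymethyl-oxolanes with high selectivity. Oxidation to the aldehyde and Ohira–Bestmann homologation then give the terminal alkyne corresponding to 8.
3. Step 4 (hydrogenolysis of the allylic/anomeric benzoate, or elimination to the 2-alkylfuran). Fallback: before hydrogenation, exchange the remaining allylic benzoate of 5 for a phenylsulfonyl group (PhSO2Na, Pd(0), retention). Hydrogenate the robust sulfone, then introduce the alkyne by substitution of the 2-sulfonyl oxolane with an alkynylzinc reagent, which also tends to improve trans selectivity.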